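Everything rests on cutting the C2–O1 bond of the dihydrobenzofuran. C2 carries both the ring oxygen O1 and a 4-hydroxy-3-methoxyphenyl ring, so a benzylic alcohol at C2 can lose water under mild acid to give a flat para-quinone methide. The phenol oxygen of the neighbouring lactone-bearing arene then adds to it. In one operation this last step makes C2–O1, closes the five-membered ring and sets C2 trans to the hydroxymethyl group on C3, whichever alcohol epimer enters. The precursor, seco-lappaol A, is the unprotected 1,2-diarylpropane-1,3-diol on the (3R,4R)-dibenzylbutyrolactone. Only its future C3 needs absolute control, which an Evans syn-aldol supplies.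

Key step: step 13

Labels: ring A is the arene of the benzyl group on lactone C3. Ring B is the arene of the benzyl group on lactone C4 and becomes the benzo ring of the dihydrobenzofuran. Ring C is the aryl group on benzofuran C2. "Future C2" and "future C3" are the open-chain carbons that become these ring atoms.

Assumption: in step 3 the (S,S) ligand is taken to give the R acid by analogy with the parent itaconates; both ligand antipodes are sold, so the other one would be used if the optical rotation of the lactone made in step 4 pointed the other way.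

Step 1
Reactants: 1 5-bromovanillin (3-bromo-4-hydroxy-5-methoxybenzaldehyde)
Product: 2 4-(benzyloxy)-3-bromo-5-methoxybenzaldehyde
Conditions: BnBr, K2CO3, DMF, 60 °C
Reagents that add atoms: benzyl bromide, BrCc1ccccc1
Why: Williamson ether synthesis on an acidic phenol; the benzyl group masks the future O1 until the penultimate step and the bromine marks the ring-B carbon that will carry C3.

Step 2
Reactants: 2 4-(benzyloxy)-3-bromo-5-methoxybenzaldehyde; 3 dimethyl succinate
Product: 4 (E)-4-[4-(benzyloxy)-3-bromo-5-methoxyphenyl]-3-(methoxycarbonyl)but-3-enoic acid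
Conditions: NaOMe, MeOH, reflux; then aq HCl
Reagents that add atoms: none
Why: Stobbe condensation of a non-enolisable aryl aldehyde (aldol addition, lactonisation, E1cB opening) gives the half-ester, and the E alkene is favoured because the aryl group avoids the ester.

Step 3
Reactants: 4 (E)-half-ester
Product: 5 (3R)-4-[4-(benzyloxy)-3-bromo-5-methoxyphenyl]-3-(methoxycarbonyl)butanoic acid
Conditions: [Rh(cod)((S,S)-Et-DuPHOS)]BF4 (0.2 mol %), H2 (5 atm), NaOMe (10 mol %), MeOH, rt
Reagents that add atoms: none
Why: Asymmetric hydrogenation of a Stobbe-derived itaconate half-ester, in which carboxylate and alkene chelate the cationic rhodium bisphospholane so that the ligand dictates the face and sets the R centre (future lactone C4); the aryl bromide and the benzyl ether are inert to this homogeneous catalyst.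

Step 4
Reactants: 5 (3R)-half-ester
Product: 7 (4R)-4-[4-(benzyloxy)-3-bromo-5-methoxybenzyl]dihydrofuran-2(3H)-one, via hydroxy acid 6 (not isolated)
Conditions: KOH (1 equiv), EtOH; CaCl2, NaBH4, −10 °C → rt; then 3 M HCl, rt
Reagents that add atoms: none
Why: Chemoselective borohydride reduction, since calcium borohydride reduces the methyl ester while the carboxylate salt is untouched, and acidification then lactonises the γ-hydroxy acid without involving the stereocentre.

Step 5
Reactants: 8 [4-(benzyloxy)-3-methoxyphenyl]methanol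
Product: 9 1-(benzyloxy)-4-(bromomethyl)-2-methoxybenzene
Conditions: PBr3, Et2O, 0 °C; used without storage
Reagents that add atoms: phosphorus tribromide, BrP(Br)Br
Why: Standard conversion of a benzylic alcohol to the bromide through its phosphite ester (SN2 displacement by bromide).

Step 6
Reactants: 7 (4R)-lactone; 9 ring-A benzyl bromide
Product: 11 (3R,4R)-3-[4-(benzyloxy)-3-methoxybenzyl]-4-[4-(benzyloxy)-3-bromo-5-methoxybenzyl]dihydrofuran-2(3H)-one, via lithium enolate 10 (not isolated)
Conditions: LiHMDS (1.05 equiv), THF, −78 °C; then 9, DMPU, −78 → −30 °C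
Reagents that add atoms: lithium hexamethyldisilazide, [Li]N([Si](C)(C)C)[Si](C)(C)C (its lithium is present only in 10)
Why: Diastereoselective lactone enolate alkylation, the classical entry to trans-dibenzylbutyrolactones, in which the bromide approaches the planar enolate anti to the C4 benzyl group and so sets C3 as R; the amide base is consumed by enolisation and leaves the aryl bromide alone at low temperature.

Step 7
Reactants: 11 (3R,4R)-bromo lactone; 12 (2-tert-butoxy-2-oxoethyl)zinc chloride (commercial ether solution)
Product: 13 tert-butyl 2-[2-(benzyloxy)-3-methoxy-5-({(3R,4R)-4-[4-(benzyloxy)-3-methoxybenzyl]-5-oxotetrahydrofuran-3-yl}methyl)phenyl]acetate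
Conditions: Pd(dba)2 (3 mol %), Q-Phos (3 mol %), THF, rt → 50 °C
Reagents that add atoms: none
Why: Palladium-catalysed α-arylation of a Reformatsky reagent (Negishi-type coupling), whose nearly neutral zinc enolate tolerates the enolisable lactone and installs in one step both carbons that become C3 and its hydroxymethyl group.

Step 8
Reactants: 13 tert-butyl arylacetate
Product: 14 2-[2-(benzyloxy)-3-methoxy-5-({(3R,4R)-4-[4-(benzyloxy)-3-methoxybenzyl]-5-oxotetrahydrofuran-3-yl}methyl)phenyl]acetic acid
Conditions: TFA, CH2Cl2, 0 °C → rt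
Reagents that add atoms: none
Why: Acidolysis of a tert-butyl ester (E1 loss of isobutene), run cold and dilute so that the aryl benzyl ethers, the lactone and both stereocentres are left as they are.

Step 9
Reactants: 14 arylacetic acid; 15 (S)-4-benzyl-2-oxazolidinone
Product: 17 (S)-4-benzyl-3-{2-[2-(benzyloxy)-3-methoxy-5-({(3R,4R)-4-[4-(benzyloxy)-3-methoxybenzyl]-5-oxotetrahydrofuran-3-yl}methyl)phenyl]acetyl}oxazolidin-2-one, via mixed pivalic anhydride 16 (not isolated)
Conditions: PivCl, Et3N, THF, −20 °C; then LiCl, 15, −20 °C → rt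
Reagents that add atoms: pivaloyl chloride, CC(C)(C)C(=O)Cl (its acyl group is present only in 16 and leaves again)
Why: N-acylation of an oxazolidinone through a mixed anhydride with LiCl activation, in which the nucleophile attacks the less hindered arylacetyl carbonyl and the amine base is too mild to form a ketene or disturb the lactone.

Step 10
Reactants: 17 arylacetyl imide; 18 4-(benzyloxy)-3-methoxybenzaldehyde (O-benzylvanillin)
Product: 21 (S)-4-benzyl-3-[(2S,3S)-3-hydroxy-3-(ring C aryl)-2-(ring B aryl)propanoyl]oxazolidin-2-one (syn aldol adduct; all three phenols benzylated; lactone intact), via (Z)-boron enolate 19 (not isolated), via boron aldolate 20 (not isolated)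
Conditions: Bu2BOTf (1.15 equiv), Et3N (1.3 equiv), CH2Cl2, −78 → 0 °C; 18, −78 → 0 °C; then pH 7 buffer, MeOH, 30 % H2O2, 0 °C
Reagents that add atoms: dibutylboron triflate, CCCCB(CCCC)OS(=O)(=O)C(F)(F)F (its boron unit is present only in 19 and 20)
Why: Evans syn-aldol, in which soft enolisation of the most acidic C–H (the imide CH2 next to ring B) gives the (Z)-boron enolate, and this meets the aldehyde in a Zimmerman–Traxler chair on the face away from the auxiliary benzyl group, so future C3 is set by the auxiliary (2S here) and future C2 comes out syn (3S); the hindered tertiary lactone α-C–H is not enolised by the single equivalent of boron reagent.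

Step 11
Reactants: 21 syn aldol adduct
Product: 22 (3R,4R)-3-[4-(benzyloxy)-3-methoxybenzyl]-4-{4-(benzyloxy)-3-[(1S,2R)-1-[4-(benzyloxy)-3-methoxyphenyl]-1,3-dihydroxypropan-2-yl]-5-methoxybenzyl}dihydrofuran-2(3H)-one
Conditions: NaBH4 (4 equiv), THF–H2O, 0 °C → rt
Reagents that add atoms: none
Why: Reductive cleavage of an N-acyloxazolidinone with aqueous borohydride, in which the exocyclic imide carbonyl is much more electrophilic than the α,β-disubstituted lactone and the transient aldehyde is reduced at once, so future C3 keeps its geometry (R now only through a change of CIP priorities) and the auxiliary is recovered.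

Step 12
Reactants: 22 tribenzyl diol
Product: 23 seco-lappaol A (3R,4R)-4-{3-[(1S,2R)-1,3-dihydroxy-1-(4-hydroxy-3-methoxyphenyl)propan-2-yl]-4-hydroxy-5-methoxybenzyl}-3-(4-hydroxy-3-methoxybenzyl)dihydrofuran-2(3H)-one
Conditions: H2 (1 atm), 10 % Pd/C, EtOAc–EtOH, rt; stopped after uptake of 3 equiv; used directly
Reagents that add atoms: none
Why: Catalytic hydrogenolysis of three aryl benzyl ethers in neutral medium, routine for lignin-type arylpropanediol models, in which the O–CH2Ph bonds cleave faster than the secondary benzylic C–OH, no base is present that could trigger retro-aldol or phenoxide chemistry, and no stereocentre is touched.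

Step 13
Reactants: 23 seco-lappaol A
Product: 25 lappaol A (3R,4R)-3-(4-hydroxy-3-methoxybenzyl)-4-{[(2S,3R)-2-(4-hydroxy-3-methoxyphenyl)-3-(hydroxymethyl)-7-methoxy-2,3-dihydrobenzofuran-5-yl]methyl}dihydrofuran-2(3H)-one, via para-quinone methide 24 (not isolated)
Conditions: p-TsOH·H2O (10 mol %), THF–CH2Cl2 (0.005 M), 4 Å MS, 0 °C → rt
Reagents that add atoms: none
Why: Protonation of the hydroxyl on future C2 and loss of water, pushed by the para hydroxyl of ring C, give the planar para-quinone methide 24, so the configuration made at this carbon in step 10 no longer matters. The reaction type is the acid-promoted closure of 2-(2-hydroxyaryl)-1-(4-hydroxyaryl)propane-1,3-diols to phenylcoumarans, familiar from lignin β-5 model chemistry and parallel to the biosynthetic ring closure. The ring-B phenol oxygen adds to the methide carbon in a 5-exo-trig closure, and rearomatisation of ring C supplies the driving force. The new C2 centre is controlled by C3, because A(1,3) strain in 24 turns the C3–H bond towards the quinoid ring and oxygen then attacks the face that leaves the aryl and hydroxymethyl groups on opposite sides; since C2–O1 can ionise again under the acid, any cis ring drains to the more stable trans (2S,3R) ring. Chemoselectivity among five hydroxyl groups comes from the substrate: only future C2 bears an ionisable benzylic C–O bond, the primary alcohol could close only to a strained oxetane, the ring-A phenol is too far away, and high dilution holds back intermolecular capture.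

Compound list
1 | 5-bromovanillin | COc1cc(C=O)cc(Br)c1O | starting material
2 | 4-(benzyloxy)-3-bromo-5-methoxybenzaldehyde | COc1cc(C=O)cc(Br)c1OCc2ccccc2 | intermediate
3 | dimethyl succinate | COC(=O)CCC(=O)OC | starting material
4 | (E)-Stobbe half-ester | COC(=O)/C(CC(=O)O)=C/c1cc(OC)c(OCc2ccccc2)c(Br)c1 | intermediate
5 | (3R)-hydrogenated half-ester | COC(=O)[C@@H](CC(=O)O)Cc1cc(OC)c(OCc2ccccc2)c(Br)c1 | intermediate
6 | (3R)-4-aryl-3-(hydroxymethyl)butanoic acid (not isolated) | OC[C@@H](CC(=O)O)Cc1cc(OC)c(OCc2ccccc2)c(Br)c1 | intermediate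
7 | (4R)-β-benzyl lactone | O=C1C[C@@H](Cc2cc(OC)c(OCc3ccccc3)c(Br)c2)CO1 | intermediate
8 | [4-(benzyloxy)-3-methoxyphenyl]methanol | COc1cc(CO)ccc1OCc2ccccc2 | starting material
9 | 1-(benzyloxy)-4-(bromomethyl)-2-methoxybenzene | COc1cc(CBr)ccc1OCc2ccccc2 | intermediate
10 | lithium enolate of 7 (not isolated) | [Li]OC1=C[C@@H](Cc2cc(OC)c(OCc3ccccc3)c(Br)c2)CO1 | intermediate
11 | (3R,4R)-trans bromo lactone | COc1cc(C[C@H]2C(=O)OC[C@@H]2Cc3cc(OC)c(OCc4ccccc4)c(Br)c3)ccc1OCc5ccccc5 | intermediate
12 | (2-tert-butoxy-2-oxoethyl)zinc chloride | CC(C)(C)OC(=O)C[Zn]Cl | starting material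
13 | tert-butyl arylacetate | COc1cc(C[C@H]2C(=O)OC[C@@H]2Cc3cc(OC)c(OCc4ccccc4)c(CC(=O)OC(C)(C)C)c3)ccc1OCc5ccccc5 | intermediate
14 | arylacetic acid | COc1cc(C[C@H]2C(=O)OC[C@@H]2Cc3cc(OC)c(OCc4ccccc4)c(CC(=O)O)c3)ccc1OCc5ccccc5 | intermediate
15 | (S)-4-benzyl-2-oxazolidinone | O=C1N[C@@H](Cc2ccccc2)CO1 | starting material
16 | mixed pivalic anhydride of 14 (not isolated) | COc1cc(C[C@H]2C(=O)OC[C@@H]2Cc3cc(OC)c(OCc4ccccc4)c(CC(=O)OC(=O)C(C)(C)C)c3)ccc1OCc5ccccc5 | intermediate
17 | arylacetyl imide | COc1cc(C[C@H]2C(=O)OC[C@@H]2Cc3cc(OC)c(OCc4ccccc4)c(CC(=O)N6C(=O)OC[C@@H]6Cc7ccccc7)c3)ccc1OCc5ccccc5 | intermediate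
18 | 4-(benzyloxy)-3-methoxybenzaldehyde | COc1cc(C=O)ccc1OCc2ccccc2 | starting material
19 | (Z)-dibutylboron enolate of 17 (not isolated) | COc1cc(C[C@H]2C(=O)OC[C@@H]2Cc3cc(OC)c(OCc4ccccc4)c(/C=C(\OB(CCCC)CCCC)N6C(=O)OC[C@@H]6Cc7ccccc7)c3)ccc1OCc5ccccc5 | intermediate
20 | dibutylboron aldolate (not isolated) | COc1cc(C[C@H]2C(=O)OC[C@@H]2Cc3cc(OC)c(OCc4ccccc4)c([C@H](C(=O)N6C(=O)OC[C@@H]6Cc7ccccc7)[C@H](OB(CCCC)CCCC)c8ccc(OCc9ccccc9)c(OC)c8)c3)ccc1OCc5ccccc5 | intermediate
21 | (2S,3S)-syn aldol adduct | COc1cc(C[C@H]2C(=O)OC[C@@H]2Cc3cc(OC)c(OCc4ccccc4)c([C@H](C(=O)N6C(=O)OC[C@@H]6Cc7ccccc7)[C@H](O)c8ccc(OCc9ccccc9)c(OC)c8)c3)ccc1OCc5ccccc5 | intermediate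
22 | tribenzyl (1S,2R)-diol | COc1cc(C[C@H]2C(=O)OC[C@@H]2Cc3cc(OC)c(OCc4ccccc4)c([C@H](CO)[C@H](O)c6ccc(OCc7ccccc7)c(OC)c6)c3)ccc1OCc5ccccc5 | intermediate
23 | seco-lappaol A | COc1cc(C[C@H]2C(=O)OC[C@@H]2Cc2cc(OC)c(O)c(c2)[C@H](CO)[C@H](O)c2ccc(O)c(OC)c2)ccc1O | intermediate
24 | para-quinone methide (C3 unchanged; exocyclic alkene geometry not fixed; not isolated) | COc1cc(C[C@H]2C(=O)OC[C@@H]2Cc2cc(OC)c(O)c(c2)[C@H](CO)C=C2C=CC(=O)C(OC)=C2)ccc1O | intermediate
25 | lappaol A | COc1cc(C[C@H]2C(=O)OC[C@@H]2Cc2cc(OC)c3c(c2)[C@H](CO)[C@@H](c2ccc(O)c(OC)c2)O3)ccc1O | target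

Total step count: 13. Longest linear sequence: 12 (steps 1–4 and 6–13, from 5-bromovanillin 1); step 5 is a one-step side branch.

Steps most likely to fail

Step 13 (key step). The ionised intermediate may shed formaldehyde from the hydroxymethyl arm on C3 (retro-Prins fragmentation). It may also be captured by a phenol of a second molecule, or equilibrate too slowly to the trans ring. The fallback sets out from 23. Bromotrimethylsilane in CH2Cl2–dioxane at 0 °C exchanges only the activated benzylic hydroxyl and gives the benzylic bromide of seco-lappaol A F1. Brief shaking of this solution with aqueous NaHCO3 eliminates HBr. The same quinone methide 24 then arises with no acid present and closes under kinetic control, again steered by C3. The fallback comes back to the route at 25.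

Step 11. Hydride may attack the lactone carbonyl or the ring carbonyl of the auxiliary. The basic medium may also cause retro-aldol cleavage or epimerisation at future C3 through the transient α-aryl aldehyde. The fallback sets out from 21. LiOH/H2O2 in THF–H2O at 0 °C removes the auxiliary by hydrolysis and gives the β-hydroxy acid F2; a lactone opened on the way recloses on acidification. BH3·THF at 0 °C reduces a free carboxylic acid much faster than a lactone, and it brings the material back to the route at 22.

Step 7. Oxidative addition into the electron-rich, ortho-alkoxy C–Br bond may be slow, with protodebromination taking over. The zinc enolate may also be quenched by proton transfer before it couples. The fallback sets out from 11. Stille coupling with allyltributylstannane (Pd(PPh3)4, toluene, 100 °C) gives the ring-B allylarene F3. Lemieux–Johnson cleavage (cat. OsO4, NaIO4, 2,6-lutidine, dioxane–H2O) gives the arylacetaldehyde F4. Pinnick oxidation (NaClO2, NaH2PO4, 2-methyl-2-butene, t-BuOH–H2O) then comes back to the route at 14 and bypasses 13 and step 8.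

Further compounds
F1 | step 13 | benzylic bromide of seco-lappaol A (Br on future C2, both epimers) | COc1cc(C[C@H]2C(=O)OC[C@@H]2Cc2cc(OC)c(O)c(c2)[C@H](CO)C(Br)c2ccc(O)c(OC)c2)ccc1O
F2 | step 11 | (2S,3S)-β-hydroxy acid from 21 | COc1cc(C[C@H]2C(=O)OC[C@@H]2Cc3cc(OC)c(OCc4ccccc4)c([C@H](C(=O)O)[C@H](O)c6ccc(OCc7ccccc7)c(OC)c6)c3)ccc1OCc5ccccc5
F3 | step 7 | (3R,4R)-4-[3-allyl-4-(benzyloxy)-5-methoxybenzyl]-3-[4-(benzyloxy)-3-methoxybenzyl]dihydrofuran-2(3H)-one | COc1cc(C[C@H]2C(=O)OC[C@@H]2Cc3cc(OC)c(OCc4ccccc4)c(CC=C)c3)ccc1OCc5ccccc5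
F4 | step 7 | ring-B arylacetaldehyde | COc1cc(C[C@H]2C(=O)OC[C@@H]2Cc3cc(OC)c(OCc4ccccc4)c(CC=O)c3)ccc1OCc5ccccc5
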